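The target is cut at the C(sp3)–C(sp) bond between C3 (the propargylic CH2, third carbon from the ester oxygen) and C4 (the diyne terminus) of the 11-(furan-2-yl)undeca-4,6-diynyl chain. One palladium/copper-catalysed alkyl Sonogashira coupling joins the complete acyl half, carried as the 3-iodopropyl ester of 19-(furan-2-yl)nonadeca-5,7-diynoic acid, to the terminal diyne 2-(octa-5,7-diyn-1-yl)furan and finishes the target. The step exploits the acidic C–H at the end of the C4–C7 diyne and the unbranched O–CH2–CH2–CH2–I tether. Catalytic metalation under carbonate base replaces a lithium acetylide, so the ester, the internal 5,7-diyne and both furan rings stay unprotected.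

Key step: step 10

Remark: the target has no stereocentre and no double-bond geometry; all compounds called starting materials are assumed to be commercially available. Both furan-bearing chains start from 2-furyllithium, which is made once as a THF solution (step 1) and divided between the two alkylations (steps 2 and 7), run in parallel.

Step 1
Reactants: 1 furan
Product: 2 2-furyllithium, obtained as a THF solution, titrated and divided between steps 2 and 7
Conditions: n-BuLi (1.0 equiv), furan (1.1 equiv), THF, 0 °C to rt, argon; solution kept at 0 °C and used the same day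
Reagents that add atoms: n-butyllithium, [Li]CCCC
Why: α-Lithiation of furan, in which n-BuLi in THF should remove the most acidic ring proton (C2–H, next to oxygen) to give a solution that is stable long enough to be divided.

Step 2
Reactants: 2 2-furyllithium (one portion of the solution); 3 1,11-dibromoundecane
Product: 4 2-(11-bromoundecyl)furan
Conditions: solution of 2 (1.0 equiv) added to 3 (3 equiv), THF, −78 °C to rt
Reagents that add atoms: none
Why: SN2 alkylation of the 2-furyllithium with a primary bromide, the excess of dibromide holding back double substitution.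

Step 3
Reactants: 4 2-(11-bromoundecyl)furan
Product: 5 2-(tridec-12-yn-1-yl)furan
Conditions: LiC≡CH·H2NCH2CH2NH2 (1.5 equiv), DMSO, rt
Reagents that add atoms: lithium acetylide–ethylenediamine complex, [Li]C#C.NCCN
Why: SN2 alkylation of an acetylide by a primary bromide in a dipolar aprotic solvent, under which the furan C–H is not metalated.

Step 4
Reactants: 6 hex-5-ynoic acid
Product: 7 6-bromohex-5-ynoic acid
Conditions: Br2 (1.1 equiv), KOH (aq., excess), 0 °C to rt; then cold dilute HCl
Reagents that add atoms: bromine, BrBr
Why: Straus bromination, in which KOBr formed from Br2 and KOH brominates the terminal alkyne C–H while the carboxylate stays in water as its salt.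

Step 5
Reactants: 5 2-(tridec-12-yn-1-yl)furan; 7 6-bromohex-5-ynoic acid
Product: 8 19-(furan-2-yl)nonadeca-5,7-diynoic acid
Conditions: CuCl (10 mol%), NH2OH·HCl (30 mol%), EtNH2 (70% aq.), MeOH/THF, 0 °C to rt, dark; then cold aqueous citric acid
Reagents that add atoms: none
Why: Cadiot–Chodkiewicz coupling of the copper acetylide of 5 with bromoalkyne 7 should give the unsymmetrical diyne, with hydroxylamine keeping copper monovalent and the halogen placed on the acid partner so that the furan never meets an electrophilic bromine source.

Step 6
Reactants: 8 19-(furan-2-yl)nonadeca-5,7-diynoic acid; 9 3-iodopropan-1-ol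
Product: 10 3-iodopropyl 19-(furan-2-yl)nonadeca-5,7-diynoate
Conditions: DCC (1.1 equiv), DMAP (10 mol%), CH2Cl2, 0 °C to rt, dark
Reagents that add atoms: none
Why: Steglich esterification under neutral conditions, which should leave the primary iodide, the diyne and the furan untouched.

Step 7
Reactants: 2 2-furyllithium (second portion of the solution); 11 1,4-dibromobutane
Product: 12 2-(4-bromobutyl)furan
Conditions: solution of 2 (1.0 equiv) added to 11 (3 equiv), THF, −78 °C to rt
Reagents that add atoms: none
Why: The same SN2 alkylation of 2-furyllithium by a primary bromide as in step 2, again with excess dibromide to favour monosubstitution.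

Step 8
Reactants: 13 1,4-bis(trimethylsilyl)buta-1,3-diyne; 12 2-(4-bromobutyl)furan
Product: 15 trimethyl[8-(furan-2-yl)octa-1,3-diyn-1-yl]silane, via lithium (trimethylsilyl)butadiynide 14 (not isolated)
Conditions: MeLi·LiBr (1.0 equiv), THF, 0 °C to rt; then 12, HMPA, −78 °C to rt
Reagents that add atoms: none
Why: MeLi removes one silyl group as Me4Si to give the monolithium diynide, which is alkylated in an SN2 reaction by the primary bromide in the presence of HMPA while the second silyl group caps the other terminus.

Step 9
Reactants: 15 trimethyl[8-(furan-2-yl)octa-1,3-diyn-1-yl]silane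
Product: 16 2-(octa-5,7-diyn-1-yl)furan
Conditions: K2CO3 (0.2 equiv), MeOH/THF, 0 °C to rt; kept in solution and used at once
Reagents that add atoms: none
Why: Base-catalysed methanolysis of the alkynyl C–Si bond (protodesilylation) should free the terminal diyne without touching the furan.

Step 10
Reactants: 10 3-iodopropyl 19-(furan-2-yl)nonadeca-5,7-diynoate; 16 2-(octa-5,7-diyn-1-yl)furan (1.3 equiv)
Product: 17 11-(furan-2-yl)undeca-4,6-diyn-1-yl 19-(furan-2-yl)nonadeca-5,7-diynoate
Conditions: [(C3H5)PdCl]2 (2.5 mol%), 1,3-bis(1-adamantyl)imidazolium chloride (5 mol%), CuI (7.5 mol%), Cs2CO3 (1.4 equiv), DMF/Et2O 1:2, 45 °C, degassed, dark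
Reagents that add atoms: none
Why: Sonogashira coupling of an unactivated primary alkyl iodide: the bulky N-heterocyclic carbene complex of zerovalent palladium, formed in the flask from the imidazolium salt and Cs2CO3, adds oxidatively to the primary C–I bond of 10, the copper diynide formed from 16, CuI and Cs2CO3 transmetalates, and reductive elimination should form the C(sp3)–C(sp) bond faster than β-hydride elimination. The closest known reaction type is the palladium/copper-catalysed alkyl Sonogashira coupling of primary alkyl bromides and iodides with terminal alkynes, applied here to a terminal conjugated diyne, which is more acidic and should metalate readily. No ring is closed and no stereocentre is formed. The step needs chemoselectivity: only the terminal C–H of 16 can be metalated because the 5,7-diyne of the acyl chain is internal, and carbonate base at 45 °C should leave the ester and both furan rings untouched, which a stoichiometric lithium acetylide would not guarantee. Oxidative homocoupling of 16 is held back by strict exclusion of oxygen and a small excess of 16.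

Compound list
1 | furan | c1ccoc1 | starting material
2 | 2-furyllithium | [Li]c1ccco1 | intermediate
3 | 1,11-dibromoundecane | BrCCCCCCCCCCCBr | starting material
4 | 2-(11-bromoundecyl)furan | BrCCCCCCCCCCCc1ccco1 | intermediate
5 | 2-(tridec-12-yn-1-yl)furan | C#CCCCCCCCCCCCc1ccco1 | intermediate
6 | hex-5-ynoic acid | C#CCCCC(=O)O | starting material
7 | 6-bromohex-5-ynoic acid | BrC#CCCCC(=O)O | intermediate
8 | 19-(furan-2-yl)nonadeca-5,7-diynoic acid | O=C(O)CCCC#CC#CCCCCCCCCCCCc1ccco1 | intermediate
9 | 3-iodopropan-1-ol | OCCCI | starting material
10 | 3-iodopropyl 19-(furan-2-yl)nonadeca-5,7-diynoate | O=C(CCCC#CC#CCCCCCCCCCCCc1ccco1)OCCCI | intermediate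
11 | 1,4-dibromobutane | BrCCCCBr | starting material
12 | 2-(4-bromobutyl)furan | BrCCCCc1ccco1 | intermediate
13 | 1,4-bis(trimethylsilyl)buta-1,3-diyne | C[Si](C)(C)C#CC#C[Si](C)(C)C | starting material
14 | lithium 4-(trimethylsilyl)buta-1,3-diyn-1-ide | [Li]C#CC#C[Si](C)(C)C | intermediate (not isolated)
15 | trimethyl[8-(furan-2-yl)octa-1,3-diyn-1-yl]silane | C[Si](C)(C)C#CC#CCCCCc1ccco1 | intermediate
16 | 2-(octa-5,7-diyn-1-yl)furan | C#CC#CCCCCc1ccco1 | intermediate
17 | 11-(furan-2-yl)undeca-4,6-diyn-1-yl 19-(furan-2-yl)nonadeca-5,7-diynoate | O=C(CCCC#CC#CCCCCCCCCCCCc1ccco1)OCCCC#CC#CCCCCc1ccco1 | target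

Total step count: 10. Longest linear sequence: 6 steps (steps 1, 2, 3, 5, 6, 10).

Steps most likely to fail

Step 10. The terminal diyne may dimerise or oligomerise at copper, or the alkylpalladium intermediate may undergo β-hydride elimination, so that the iodide is consumed without coupling. The fallback makes the same C3–C4 bond by classical acetylide alkylation before the ester exists. It sets out from 16: n-BuLi in THF at −78 °C and then 2-(3-bromopropoxy)oxane in THF/HMPA should give racemic 2-{[11-(furan-2-yl)undeca-4,6-diyn-1-yl]oxy}oxane F1. PPTS in MeOH should free 11-(furan-2-yl)undeca-4,6-diyn-1-ol F2. DCC/DMAP esterification of F2 with acid 8 (used in place of iodide 10) comes back to the route at 17.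

Step 8. Over-desilylation to the dilithium diynide may lead to double alkylation, or substitution of the bromide by the stabilised diynide may be slow and lose out to elimination. The fallback builds the diyne by an sp–sp coupling instead. It sets out from 12: LiC≡CH·H2NCH2CH2NH2 in DMSO should give 2-(hex-5-yn-1-yl)furan F3. Cadiot–Chodkiewicz coupling of F3 with (bromoethynyl)tri(propan-2-yl)silane (CuCl, NH2OH·HCl, aqueous EtNH2, MeOH) should give tri(propan-2-yl)[8-(furan-2-yl)octa-1,3-diyn-1-yl]silane F4. Bu4NF in THF at 0 °C then comes back to the route at 16.

Step 5. The bromoalkynoic acid may homocouple, and the lipophilic alkyne 5 may mix poorly with the aqueous amine phase, giving low conversion. The fallback moves the halogen to the lipophilic partner so that the water-soluble carboxylate serves as the copper acetylide. It sets out from 5: n-BuLi in THF at −78 °C and then 1,2-dibromo-1,1,2,2-tetrachloroethane should give 2-(13-bromotridec-12-yn-1-yl)furan F5, brominated at the acetylide carbon and not at the furan ring. Cadiot–Chodkiewicz coupling of F5 with hex-5-ynoic acid 6 (CuCl, NH2OH·HCl, aqueous EtNH2, MeOH) comes back to the route at 8.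

Further compounds
F1 | step 10 | 2-{[11-(furan-2-yl)undeca-4,6-diyn-1-yl]oxy}oxane | C1CCCC(O1)OCCCC#CC#CCCCCc1ccco1
F2 | step 10 | 11-(furan-2-yl)undeca-4,6-diyn-1-ol | OCCCC#CC#CCCCCc1ccco1
F3 | step 8 | 2-(hex-5-yn-1-yl)furan | C#CCCCCc1ccco1
F4 | step 8 | tri(propan-2-yl)[8-(furan-2-yl)octa-1,3-diyn-1-yl]silane | CC(C)[Si](C(C)C)(C(C)C)C#CC#CCCCCc1ccco1
F5 | step 5 | 2-(13-bromotridec-12-yn-1-yl)furan | BrC#CCCCCCCCCCCCc1ccco1
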